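**Plan**

- Retrosynthesis: the aryl–C(=O) bond is cut first, which turns the cis C3 hydroxymethyl and C4 aroyl groups into a cis-fused γ-lactone plus 3,4-dimethoxyphenyllithium. A traceless methyl ester is then placed on C4 and the oxolane is cut at O1–C2 and C4–C5 into formaldehyde and a lactone-fused donor–acceptor cyclopropane. The cyclopropane is cut into a Z-cinnamyl silyl ether and a malonate carbene.
- Enabling feature: in the oxolane ring (O1, C2–C5) C2 carries the electron-rich trimethoxyphenyl donor, C4 a carbonyl acceptor, C3 lies between them and C5 is unsubstituted. C2–C3–C4 is therefore a masked donor–acceptor cyclopropane and O1–C5 is formaldehyde. The C3 CH2O group and the C4 carbonyl carbon are cis and can be tied as a five-membered lactone.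
- Forward order: Z-alkene, then cyclopropane ring, then lactone ring, then oxolane ring by (3+2) annulation, then loss of the ester, then lactone opening to the aryl ketone.
- Stereochemistry: C3 (and a provisional C2) come from ligand-controlled cyclopropanation of the Z-alkene, C2 is then inverted in the annulation, and C4 is fixed by the obligatory cis ring fusion when the ester is removed.

Key step: step 7

Assumption: formaldehyde is charged as commercial paraformaldehyde and depolymerised by the Lewis acid in the flask; the bisoxazoline antipode that leads to the (2R,3R)-cyclopropane is taken to be chosen after a trial run, since both antipodes are accessible.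

**Step 1**
Reactants: 1 5-iodo-1,2,3-trimethoxybenzene; 2 prop-2-yn-1-ol
Product: 3 3-(3,4,5-trimethoxyphenyl)prop-2-yn-1-ol
Conditions: PdCl2(PPh3)2 (2 mol %), CuI (4 mol %), Et3N, THF, rt
Reagents that add atoms: none
Why: Sonogashira coupling of an aryl iodide with a terminal alkyne runs at room temperature and tolerates the free hydroxyl group.

**Step 2**
Reactants: 3 3-(3,4,5-trimethoxyphenyl)prop-2-yn-1-ol
Product: 4 (Z)-3-(3,4,5-trimethoxyphenyl)prop-2-en-1-ol
Conditions: H2 (1 atm), Pd/CaCO3 poisoned with Pb(OAc)2 (Lindlar catalyst), quinoline, EtOAc, rt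
Reagents that add atoms: none
Why: Lindlar semihydrogenation adds both hydrogens to the same face of the alkyne and should stop at the Z-alkene, whose geometry later becomes the cis relationship on the cyclopropane.

**Step 3**
Reactants: 4 (Z)-3-(3,4,5-trimethoxyphenyl)prop-2-en-1-ol
Product: 5 (Z)-tert-butyldimethyl{[3-(3,4,5-trimethoxyphenyl)prop-2-en-1-yl]oxy}silane
Conditions: TBSCl, imidazole, CH2Cl2, 0 °C to rt
Reagents that add atoms: tert-butyldimethylsilyl chloride, CC(C)(C)[Si](C)(C)Cl
Why: Standard silylation of a primary alcohol removes the O–H bond that would otherwise intercept the copper carbene by O–H insertion.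

**Step 4**
Reactants: 6 dimethyl malonate
Product: 7 dimethyl 2-(phenyl-λ3-iodanylidene)propanedioate
Conditions: PhI(OAc)2, KOH, MeCN, 0 °C
Reagents that add atoms: (diacetoxyiodo)benzene, CC(=O)OI(OC(C)=O)c1ccccc1
Why: Condensation of the malonate anion with the trivalent iodine reagent is the standard preparation of malonate iodonium ylides, which transfer the malonate carbene to copper at or below room temperature.

**Step 5**
Reactants: 5 (Z)-tert-butyldimethyl{[3-(3,4,5-trimethoxyphenyl)prop-2-en-1-yl]oxy}silane; 7 dimethyl 2-(phenyl-λ3-iodanylidene)propanedioate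
Product: 8 dimethyl (2R,3R)-2-{[(tert-butyldimethylsilyl)oxy]methyl}-3-(3,4,5-trimethoxyphenyl)cyclopropane-1,1-dicarboxylate
Conditions: [Cu(MeCN)4]PF6 (5 mol %, monovalent copper), chiral side-arm bisoxazoline ligand (6 mol %), 4 Å MS, PhMe, 0 °C to rt, 7 added in portions
Reagents that add atoms: none
Why: In this copper-bisoxazoline-catalysed asymmetric cyclopropanation the electrophilic copper malonate carbene adds to the electron-rich Z-styrenyl double bond in a concerted syn fashion, so the Z geometry gives aryl and silyloxymethyl cis, while the chiral ligand selects the alkene face and thereby sets both stereocentres.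

**Step 6**
Reactants: 8 dimethyl (2R,3R)-2-{[(tert-butyldimethylsilyl)oxy]methyl}-3-(3,4,5-trimethoxyphenyl)cyclopropane-1,1-dicarboxylate
Product: 10 methyl (1S,5R,6R)-2-oxo-6-(3,4,5-trimethoxyphenyl)-3-oxabicyclo[3.1.0]hexane-1-carboxylate, via hydroxy diester 9 (not isolated)
Conditions: HF·pyridine, THF/pyridine, 0 °C to rt; then PPTS (cat.), PhMe, 50 °C
Reagents that add atoms: none
Why: Fluoride-mediated desilylation frees alcohol 9, which is cis to one of the two ester groups and should close onto it by acid-catalysed lactonisation, leaving the aryl group endo and making C1 a stereocentre dictated by the existing ones.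

**Step 7**
Reactants: 10 methyl (1S,5R,6R)-2-oxo-6-(3,4,5-trimethoxyphenyl)-3-oxabicyclo[3.1.0]hexane-1-carboxylate; 11 formaldehyde
Product: 13 methyl (1R,5R,6S)-2-oxo-6-(3,4,5-trimethoxyphenyl)-3,7-dioxabicyclo[3.3.0]octane-1-carboxylate, via oxocarbenium enolate 12 (not isolated)
Conditions: Sn(OTf)2 (10 mol %), paraformaldehyde (5 equiv of CH2O), ClCH2CH2Cl, rt to 45 °C
Reagents that add atoms: none
Why: Proposed new method: Sn(OTf)2 (divalent tin) should chelate the lactone and ester carbonyl groups on C1 of 10 and polarise the strained C1–C6 bond, so that the oxygen of monomeric formaldehyde attacks the benzylic carbon C6 from the side opposite C1 (the O1–C2 bond of the oxolane) to give oxocarbenium enolate 12, whose tin enolate then adds to the CH2=O+ carbon (the C4–C5 bond). The closest known reaction type is the Lewis-acid-catalysed (3+2) annulation of 2-aryl cyclopropane-1,1-diesters with aryl and alkyl aldehydes, which is stereospecific with inversion at the donor carbon; new here are formaldehyde as the aldehyde and a lactone-fused cyclopropane as its partner. The oxolane closes by an aldol-type 5-(enolexo)-endo-trig attack of the enolate carbon on the oxocarbenium ion, the mode through which the known aldehyde annulations close. The aryl-bearing carbon is set by inversion relative to the untouched neighbouring stereocentre C5, which turns the endo aryl group of 10 into the exo aryl group of 13 (2,3-trans in the oxolane), and the quaternary carbon is fixed because a 3,7-dioxabicyclo[3.3.0]octane can only be cis-fused. The step needs capture by formaldehyde to outpace ionisation-driven elimination, arene alkylation and formaldehyde oligomerisation; the substrate helps through the strain of the bicyclic cyclopropane, the only moderate donor strength of the 3,4,5-trimethoxyphenyl group and the absence of a ketone acceptor that could close a dihydrofuran by Cloke–Wilson rearrangement. Should the benzylic carbon ionise after all, C5 still holds the absolute configuration and the exo-aryl isomer is also the thermodynamically preferred one on the convex face of the bicycle.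

**Step 8**
Reactants: 13 methyl (1R,5R,6S)-2-oxo-6-(3,4,5-trimethoxyphenyl)-3,7-dioxabicyclo[3.3.0]octane-1-carboxylate
Product: 15 (1R,5R,6S)-6-(3,4,5-trimethoxyphenyl)-3,7-dioxabicyclo[3.3.0]octan-2-one, via lithium carboxylate 14 (not isolated)
Conditions: LiCl, H2O, DMSO, 140 °C
Reagents that add atoms: none
Why: In this Krapcho demethoxycarbonylation chloride removes the ester methyl group, carboxylate 14 loses CO2, and the new C1–H bond can only form on the face that keeps the two five-membered rings cis-fused, which sets the cis relationship between the C3 arm and the C4 carbonyl of the target.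

**Step 9**
Reactants: 15 (1R,5R,6S)-6-(3,4,5-trimethoxyphenyl)-3,7-dioxabicyclo[3.3.0]octan-2-one; 16 4-bromo-1,2-dimethoxybenzene
Product: 19 Magnone B, via 3,4-dimethoxyphenyllithium 17 (not isolated), via lithium hemiketalate 18 (not isolated)
Conditions: 16, n-BuLi, THF, −78 °C; then 15, THF, −78 °C; AcOH, −78 °C to rt
Reagents that add atoms: none
Why: Bromine–lithium exchange gives aryllithium 17, which should add once to the lactone carbonyl at −78 °C because the tetrahedral adduct 18 persists until the cold acidic quench, when it opens to the γ-hydroxy aryl ketone without touching any stereocentre.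

**Compound list**

1 | 5-iodo-1,2,3-trimethoxybenzene | COc1cc(I)cc(OC)c1OC | starting material
2 | prop-2-yn-1-ol (propargyl alcohol) | OCC#C | starting material
3 | 3-(3,4,5-trimethoxyphenyl)prop-2-yn-1-ol | COc1cc(C#CCO)cc(OC)c1OC | intermediate
4 | (Z)-3-(3,4,5-trimethoxyphenyl)prop-2-en-1-ol | COc1cc(/C=C\CO)cc(OC)c1OC | intermediate
5 | (Z)-tert-butyldimethyl{[3-(3,4,5-trimethoxyphenyl)prop-2-en-1-yl]oxy}silane | COc1cc(/C=C\CO[Si](C)(C)C(C)(C)C)cc(OC)c1OC | intermediate
6 | dimethyl malonate | COC(=O)CC(=O)OC | starting material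
7 | dimethyl 2-(phenyl-λ3-iodanylidene)propanedioate (phenyliodonium ylide of dimethyl malonate) | COC(=O)[C-](C(=O)OC)[I+]c1ccccc1 | intermediate
8 | dimethyl (2R,3R)-2-{[(tert-butyldimethylsilyl)oxy]methyl}-3-(3,4,5-trimethoxyphenyl)cyclopropane-1,1-dicarboxylate (aryl and silyloxymethyl cis) | COC(=O)C1(C(=O)OC)[C@H](CO[Si](C)(C)C(C)(C)C)[C@@H]1c2cc(OC)c(OC)c(OC)c2 | intermediate
9 | dimethyl (2R,3R)-2-(hydroxymethyl)-3-(3,4,5-trimethoxyphenyl)cyclopropane-1,1-dicarboxylate (not isolated) | COC(=O)C1(C(=O)OC)[C@H](CO)[C@@H]1c2cc(OC)c(OC)c(OC)c2 | intermediate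
10 | methyl (1S,5R,6R)-2-oxo-6-(3,4,5-trimethoxyphenyl)-3-oxabicyclo[3.1.0]hexane-1-carboxylate (aryl endo, cis to C4) | O=C1OC[C@@H]2[C@H](c3cc(OC)c(OC)c(OC)c3)[C@]12C(=O)OC | intermediate
11 | formaldehyde (charged as paraformaldehyde) | C=O | starting material
12 | ring-opened oxocarbenium enolate, drawn as the zwitterion without tin; both stereocentres as in 13 (not isolated) | C=[O+][C@H](c1cc(OC)c(OC)c(OC)c1)[C@H]1COC(=O)C1=C([O-])OC | intermediate
13 | methyl (1R,5R,6S)-2-oxo-6-(3,4,5-trimethoxyphenyl)-3,7-dioxabicyclo[3.3.0]octane-1-carboxylate (cis-fused, aryl exo) | O=C1[C@@]2(C(=O)OC)CO[C@H](c3cc(OC)c(OC)c(OC)c3)[C@H]2CO1 | intermediate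
14 | lithium (1R,5R,6S)-2-oxo-6-(3,4,5-trimethoxyphenyl)-3,7-dioxabicyclo[3.3.0]octane-1-carboxylate (not isolated) | O=C1[C@@]2(C(=O)[O-])CO[C@H](c3cc(OC)c(OC)c(OC)c3)[C@H]2CO1.[Li+] | intermediate
15 | (1R,5R,6S)-6-(3,4,5-trimethoxyphenyl)-3,7-dioxabicyclo[3.3.0]octan-2-one (cis-fused, aryl exo) | O=C1[C@H]2CO[C@H](c3cc(OC)c(OC)c(OC)c3)[C@H]2CO1 | intermediate
16 | 4-bromo-1,2-dimethoxybenzene | COc1ccc(Br)cc1OC | starting material
17 | 3,4-dimethoxyphenyllithium (not isolated) | COc1ccc([Li])cc1OC | intermediate
18 | lithium 2-(3,4-dimethoxyphenyl)-6-(3,4,5-trimethoxyphenyl)-3,7-dioxabicyclo[3.3.0]octan-2-olate, ring stereocentres as in 15, hemiketal carbon unassigned (not isolated) | [Li+].[O-]C1(c3ccc(OC)c(OC)c3)[C@H]2CO[C@H](c4cc(OC)c(OC)c(OC)c4)[C@H]2CO1 | intermediate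
19 | Magnone B, (3,4-dimethoxyphenyl)[(3R,4R,5S)-4-(hydroxymethyl)-5-(3,4,5-trimethoxyphenyl)oxolan-3-yl]methanone | COc1ccc(C(=O)[C@H]2CO[C@H](c3cc(OC)c(OC)c(OC)c3)[C@H]2CO)cc1OC | target

**Step count**

Total steps: 9. Longest linear sequence: 8 (steps 1, 2, 3, 5, 6, 7, 8, 9); step 4 is a one-step branch.

**Steps most likely to fail**

Step 7 (new method). Formaldehyde is a weak nucleophile that polymerises readily, so opening of the activated cyclopropane may be outrun by ionisation at the benzylic carbon, followed by elimination, arene alkylation or loss of stereochemical fidelity. The fallback builds the oxolane stepwise by known reactions, setting out from 8 and returning at 13.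
- Lewis-acid-catalysed methanolysis of the cyclopropane (Yb(OTf)3, MeOH, CH2Cl2) should open 8 at the benzylic carbon to dimethyl 2-[(2R)-3-{[tert-butyl(dimethyl)silyl]oxy}-1-methoxy-1-(3,4,5-trimethoxyphenyl)propan-2-yl]propanedioate F1.
- Tollens-type hydroxymethylation of the malonate C–H with aqueous formaldehyde and K2CO3 in THF should give dimethyl 2-[(2R)-3-{[tert-butyl(dimethyl)silyl]oxy}-1-methoxy-1-(3,4,5-trimethoxyphenyl)propan-2-yl]-2-(hydroxymethyl)propanedioate F2.
- A catalytic acid (CSA or BF3·OEt2, CH2Cl2, low temperature) ionises the benzylic methyl ether and the primary hydroxyl group closes the ring under thermodynamic control with the aryl group trans to the silyloxymethyl arm. This should give dimethyl (4R,5S)-4-{[(tert-butyldimethylsilyl)oxy]methyl}-5-(3,4,5-trimethoxyphenyl)oxolane-3,3-dicarboxylate F3.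
- HF·pyridine followed by PPTS removes the silyl group and lactonises the freed alcohol onto the cis ester, which gives 13.

Step 5. Carbene transfer to a cis-disubstituted alkene may be sluggish (the ylide decomposing faster than it is transferred), or the ligand may discriminate the two alkene faces poorly. The fallback delivers the carbene intramolecularly, setting out from 4 and returning at 10.
- Acylation of 4 with methyl malonyl chloride (pyridine, CH2Cl2, 0 °C) gives methyl (2Z)-3-(3,4,5-trimethoxyphenyl)prop-2-en-1-yl propanedioate F4.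
- Diazo transfer with 4-acetamidobenzenesulfonyl azide and Et3N in MeCN gives methyl (2Z)-3-(3,4,5-trimethoxyphenyl)prop-2-en-1-yl 2-diazopropanedioate F5.
- Intramolecular cyclopropanation with [Cu(MeCN)4]PF6 and a chiral bisoxazoline ligand closes cyclopropane and lactone together to 10. The tether guarantees the endo aryl geometry; any shortfall in enantiomeric purity would be made up by recrystallisation of 10 or 15.

Step 9. The ketone released from the hemiketalate may take up a second equivalent of aryllithium, or the organolithium may act as a base and cause enolisation or epimerisation at C4. The fallback passes through a Weinreb amide, setting out from 15 and returning at 19.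
- Opening of the lactone with the chloromagnesium amide made from Me(MeO)NH·HCl and i-PrMgCl (THF, −20 °C) gives (3R,4R,5S)-4-(hydroxymethyl)-N-methoxy-N-methyl-5-(3,4,5-trimethoxyphenyl)oxolane-3-carboxamide F6.
- Immediate silylation (TBSCl, imidazole) gives (3R,4R,5S)-4-{[(tert-butyldimethylsilyl)oxy]methyl}-N-methoxy-N-methyl-5-(3,4,5-trimethoxyphenyl)oxolane-3-carboxamide F7.
- Aryllithium 17, generated from 16 as in step 9, adds once to the amide and after an AcOH quench gives [(3R,4R,5S)-4-{[(tert-butyldimethylsilyl)oxy]methyl}-5-(3,4,5-trimethoxyphenyl)oxolan-3-yl](3,4-dimethoxyphenyl)methanone F8.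
- Buffered HF·pyridine removes the silyl group to give 19.

**Further compounds**

F1 | step 7 | dimethyl 2-[(2R)-3-{[tert-butyl(dimethyl)silyl]oxy}-1-methoxy-1-(3,4,5-trimethoxyphenyl)propan-2-yl]propanedioate (benzylic carbon as formed) | COC(=O)C(C(=O)OC)[C@H](CO[Si](C)(C)C(C)(C)C)C(OC)c1cc(OC)c(OC)c(OC)c1
F2 | step 7 | dimethyl 2-[(2R)-3-{[tert-butyl(dimethyl)silyl]oxy}-1-methoxy-1-(3,4,5-trimethoxyphenyl)propan-2-yl]-2-(hydroxymethyl)propanedioate | COC(=O)C(CO)(C(=O)OC)[C@H](CO[Si](C)(C)C(C)(C)C)C(OC)c1cc(OC)c(OC)c(OC)c1
F3 | step 7 | dimethyl (4R,5S)-4-{[(tert-butyldimethylsilyl)oxy]methyl}-5-(3,4,5-trimethoxyphenyl)oxolane-3,3-dicarboxylate | COC(=O)C1(C(=O)OC)CO[C@H](c2cc(OC)c(OC)c(OC)c2)[C@H]1CO[Si](C)(C)C(C)(C)C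
F4 | step 5 | methyl (2Z)-3-(3,4,5-trimethoxyphenyl)prop-2-en-1-yl propanedioate | COC(=O)CC(=O)OC/C=C\c1cc(OC)c(OC)c(OC)c1
F5 | step 5 | methyl (2Z)-3-(3,4,5-trimethoxyphenyl)prop-2-en-1-yl 2-diazopropanedioate | COC(=O)C(=[N+]=[N-])C(=O)OC/C=C\c1cc(OC)c(OC)c(OC)c1
F6 | step 9 | (3R,4R,5S)-4-(hydroxymethyl)-N-methoxy-N-methyl-5-(3,4,5-trimethoxyphenyl)oxolane-3-carboxamide | CON(C)C(=O)[C@H]1CO[C@H](c2cc(OC)c(OC)c(OC)c2)[C@H]1CO
F7 | step 9 | (3R,4R,5S)-4-{[(tert-butyldimethylsilyl)oxy]methyl}-N-methoxy-N-methyl-5-(3,4,5-trimethoxyphenyl)oxolane-3-carboxamide | CON(C)C(=O)[C@H]1CO[C@H](c2cc(OC)c(OC)c(OC)c2)[C@H]1CO[Si](C)(C)C(C)(C)C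
F8 | step 9 | [(3R,4R,5S)-4-{[(tert-butyldimethylsilyl)oxy]methyl}-5-(3,4,5-trimethoxyphenyl)oxolan-3-yl](3,4-dimethoxyphenyl)methanone | COc1ccc(C(=O)[C@H]2CO[C@H](c3cc(OC)c(OC)c(OC)c3)[C@H]2CO[Si](C)(C)C(C)(C)C)cc1OC
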